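**Plan**

- Retrosynthetic cuts: first the C9'' acetate and the five O–Si bonds; then ring C at C4a–C4, C4–C3 and O1–C2; then the alkyne at C1'–C(sp), and the side chain at C7''–C(aryl) and C8''–O4'.
- Enabling feature: C4 of ring C is an isolated carbonyl carbon held between C4a of ring A and C3, and O1 ties C8a of ring A to C2, the carbon that carries ring B. Ring C is therefore the sum of an ortho-iodophenol (ring A), carbon monoxide and an aryl alkyne (ring B).
- Forward order: ring A is prepared as a 2-iodo-3,5-bis(silyloxy)phenol. The β-aryl ether side chain is assembled on a 4-bromo-2,6-dimethoxyphenyl unit (ring B), and the bromide is turned into a terminal alkyne. Ring C is closed last by palladium-catalysed carbonylative annulation, followed by global desilylation and lipase acetylation of the primary hydroxyl.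
- Stereochemistry: C8'' comes from (S)-but-3-ene-1,2-diol through one Mitsunobu inversion. C7'' is set by Felkin–Anh (non-chelation) addition of an aryltitanium reagent to the α-aryloxy aldehyde, which gives the anti (7''R,8''S) pair. No later step touches either centre.

Key step: step 11

Remark: C7'', C8'' and C9'' denote the benzylic carbinol carbon, the aryloxy-bearing carbon and the acetoxymethyl carbon of the side chain; the target is read as the (7''R,8''S) anti (erythro) isomer. TBSO = tert-butyldimethylsilyloxy, TIPSO = triisopropylsilyloxy; anhydrous phloroglucinol is assumed.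

**Route**

Step 1
Reactants: 1 phloroglucinol
Product: 2 3,5-bis(TIPSO)phenol
Conditions: TIPSCl (2.0 equiv), imidazole, DMF, 0 °C → rt
Reagents that add atoms: triisopropylsilyl chloride, CC(C)[Si](Cl)(C(C)C)C(C)C
Why: Imidazole-promoted silylation of the three equivalent phenols is statistical, so with two equivalents of TIPSCl the bis-silyl ether should predominate and be separable by chromatography from the less polar tris-ether and the more polar mono-ether, both of which can be recycled.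

Step 2
Reactants: 2 3,5-bis(TIPSO)phenol
Product: 3 2-iodo-3,5-bis(TIPSO)phenol
Conditions: NIS (1.0 equiv), CH2Cl2, −20 → 0 °C, dark
Reagents that add atoms: N-iodosuccinimide, O=C1CCC(=O)N1I
Why: Electrophilic aromatic iodination of the activated phenol should go to C2, ortho to the free hydroxyl, because the only other site (C4) lies between two bulky triisopropylsilyloxy groups, and one equivalent of reagent at low temperature limits over-iodination.

Step 3
Reactants: 4 (S)-but-3-ene-1,2-diol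
Product: 5 (S)-1-(TBSO)but-3-en-2-ol
Conditions: TBSCl (1.05 equiv), imidazole, CH2Cl2, 0 °C
Reagents that add atoms: tert-butyldimethylsilyl chloride, CC(C)(C)[Si](C)(C)Cl
Why: Silylation with TBSCl is selective for the primary over the secondary hydroxyl, and the stereocentre is not involved and stays S.

Step 4
Reactants: 5 (S)-1-(TBSO)but-3-en-2-ol; 6 4-bromo-2,6-dimethoxyphenol
Product: 7 (R)-5-bromo-2-{[1-(TBSO)but-3-en-2-yl]oxy}-1,3-dimethoxybenzene
Conditions: PPh3, DIAD, THF, 0 °C → rt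
Reagents that add atoms: none
Why: In this Mitsunobu etherification the phenoxide displaces the oxyphosphonium-activated secondary carbinol by SN2, so the S centre is inverted to R and becomes C8'' of the target.

Step 5
Reactants: 7 (R)-5-bromo-2-{[1-(TBSO)but-3-en-2-yl]oxy}-1,3-dimethoxybenzene
Product: 8 (S)-2-(4-bromo-2,6-dimethoxyphenoxy)-3-(TBSO)propanal
Conditions: O3, CH2Cl2, −78 °C (Sudan Red 7B end point); then PPh3, −78 °C → rt; used crude
Reagents that add atoms: ozone, [O-][O+]=O
Why: Ozonolysis with reductive work-up cleaves the terminal alkene much faster than it attacks the aryl ether ring at −78 °C and breaks no bond at the stereocentre, whose descriptor changes from R to S only because the formyl group outranks CH2OSi.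

Step 6
Reactants: 9 4-bromo-2-methoxyphenol
Product: 10 (4-bromo-2-methoxyphenoxy)triisopropylsilane
Conditions: TIPSCl, imidazole, DMF, rt
Reagents that add atoms: triisopropylsilyl chloride, CC(C)[Si](Cl)(C(C)C)C(C)C
Why: This is a standard phenol silylation, and the TIPS ether withstands the organometallic chemistry that follows.

Step 7
Reactants: 10 (4-bromo-2-methoxyphenoxy)triisopropylsilane; 8 (S)-2-(4-bromo-2,6-dimethoxyphenoxy)-3-(TBSO)propanal
Product: 13 (1R,2S)-2-(4-bromo-2,6-dimethoxyphenoxy)-3-(TBSO)-1-[3-methoxy-4-(TIPSO)phenyl]propan-1-ol, via aryllithium 11 (not isolated), via aryltitanium triisopropoxide 12 (not isolated)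
Conditions: n-BuLi, THF, −78 °C; ClTi(OiPr)3, −78 → −40 °C; then 8, −78 → 0 °C; aq NH4Cl
Reagents that add atoms: none
Why: Bromine–lithium exchange and transmetalation give a weakly basic, weakly Lewis acidic aryltitanium reagent that adds to the α-aryloxy aldehyde without chelation or enolisation, so the polar Felkin–Anh transition state (C–OAr bond anti to the incoming aryl group, attack past the hydrogen) should set C7'' as R, anti to the existing 8''S centre.

Step 8
Reactants: 13 (1R,2S)-2-(4-bromo-2,6-dimethoxyphenoxy)-3-(TBSO)-1-[3-methoxy-4-(TIPSO)phenyl]propan-1-ol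
Product: 14 (1R,2S)-2-(4-bromo-2,6-dimethoxyphenoxy)-1,3-bis(TBSO)-1-[3-methoxy-4-(TIPSO)phenyl]propane
Conditions: TBSOTf, 2,6-lutidine, CH2Cl2, −78 → 0 °C
Reagents that add atoms: tert-butyldimethylsilyl trifluoromethanesulfonate, CC(C)(C)[Si](C)(C)OS(=O)(=O)C(F)(F)F
Why: Silylation of the hindered secondary benzylic alcohol with the silyl triflate and a hindered base is fast at low temperature and leaves both stereocentres untouched.

Step 9
Reactants: 14 (1R,2S)-2-(4-bromo-2,6-dimethoxyphenoxy)-1,3-bis(TBSO)-1-[3-methoxy-4-(TIPSO)phenyl]propane; 15 ethynyltrimethylsilane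
Product: 16 (1R,2S)-1,3-bis(TBSO)-2-[2,6-dimethoxy-4-(trimethylsilylethynyl)phenoxy]-1-[3-methoxy-4-(TIPSO)phenyl]propane
Conditions: PdCl2(PhCN)2 (3 mol %), P(t-Bu)3·HBF4 (6 mol %), CuI (3 mol %), iPr2NH, dioxane, rt → 40 °C
Reagents that add atoms: none
Why: In this Sonogashira coupling the electron-rich aryl bromide has both ortho positions free, and the bulky electron-rich phosphine allows oxidative addition to zerovalent palladium near room temperature, which spares the silyl ethers.

Step 10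
Reactants: 16 (1R,2S)-1,3-bis(TBSO)-2-[2,6-dimethoxy-4-(trimethylsilylethynyl)phenoxy]-1-[3-methoxy-4-(TIPSO)phenyl]propane
Product: 17 (1R,2S)-1,3-bis(TBSO)-2-(4-ethynyl-2,6-dimethoxyphenoxy)-1-[3-methoxy-4-(TIPSO)phenyl]propane
Conditions: K2CO3 (0.2 equiv), MeOH–THF, 0 °C
Reagents that add atoms: none
Why: Carbonate-catalysed methanolysis of the C(sp)–Si bond is much faster than cleavage of the hindered aryl TIPS ether or the alkyl TBS ethers.

Step 11
Reactants: 3 2-iodo-3,5-bis(TIPSO)phenol; 17 (1R,2S)-1,3-bis(TBSO)-2-(4-ethynyl-2,6-dimethoxyphenoxy)-1-[3-methoxy-4-(TIPSO)phenyl]propane; 18 carbon monoxide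
Product: 21 2-{4-[(1R,2S)-1,3-bis(TBSO)-1-[3-methoxy-4-(TIPSO)phenyl]propan-2-yl]oxy-3,5-dimethoxyphenyl}-5,7-bis(TIPSO)-4H-chromen-4-one, via 2-hydroxyaryl ynone 19 (not isolated), via diethylamino enone 20 (not isolated)
Conditions: PdCl2(dppf) (5 mol %; dppf = 1,1'-bis(diphenylphosphino)ferrocene), CO (10 bar), Et2NH–THF (1:1), 80 °C
Reagents that add atoms: none
Why: Zerovalent palladium, formed in the flask from the divalent precatalyst PdCl2(dppf), inserts into the C–I bond of 3, CO inserts to give an aroylpalladium iodide, and amine-assisted alkynylation by 17 with reductive elimination releases ynone 19, which creates C4a–C4 and C4–C3. Et2NH then adds to the ynone to give enaminone 20, and the phenol oxygen attacks C2 and expels the amine, which creates O1–C2. The closest known reaction type is the palladium-catalysed carbonylative Sonogashira coupling and annulation of 2-iodophenols with terminal aryl alkynes in Et2NH, an established flavone synthesis. Ring C closes in the 6-endo mode (6-endo-dig with respect to the ynone, carried out as conjugate addition and elimination on the enaminone), and no stereocentre is formed. The step needs CO insertion ahead of direct alkynylation, which CO pressure and the absence of a copper co-catalyst secure, and 6-endo closure in place of 5-exo closure to an aurone, which is secured because the amine makes C2 the only electrophilic carbon within reach of the single free hydroxyl beside the iodide. The weakly basic medium should leave the silyl ethers intact, and C7'' and C8'' carry no acidic hydrogen, so their configuration is not at risk.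

Step 12
Reactants: 21 2-{4-[(1R,2S)-1,3-bis(TBSO)-1-[3-methoxy-4-(TIPSO)phenyl]propan-2-yl]oxy-3,5-dimethoxyphenyl}-5,7-bis(TIPSO)-4H-chromen-4-one
Product: 22 5,7-dihydroxy-2-{4-[(1R,2S)-1,3-dihydroxy-1-(4-hydroxy-3-methoxyphenyl)propan-2-yl]oxy-3,5-dimethoxyphenyl}-4H-chromen-4-one
Conditions: TBAF, AcOH (1:1, excess), THF, 0 °C → rt
Reagents that add atoms: none
Why: Fluoride cleaves all five Si–O bonds, and acetic acid keeps the medium near neutral so that the 4-hydroxybenzylic alcohol does not ionise to a quinone methide and neither stereocentre epimerises.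

Step 13
Reactants: 22 5,7-dihydroxy-2-{4-[(1R,2S)-1,3-dihydroxy-1-(4-hydroxy-3-methoxyphenyl)propan-2-yl]oxy-3,5-dimethoxyphenyl}-4H-chromen-4-one
Product: 23 (2S,3R)-2-[4-(5,7-dihydroxy-4-oxo-4H-chromen-2-yl)-2,6-dimethoxyphenoxy]-3-hydroxy-3-(4-hydroxy-3-methoxyphenyl)propyl acetate (CNP0157817.1)
Conditions: immobilised Candida antarctica lipase B, vinyl acetate, THF, 40 °C
Reagents that add atoms: vinyl acetate, C=COC(C)=O
Why: Lipase-catalysed transesterification with an irreversible acyl donor should acylate only the unhindered primary hydroxyl, because the three phenols and the secondary benzylic hydroxyl flanked by two bulky groups are not accepted at a useful rate.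

**Compound list**

1 | phloroglucinol | Oc1cc(O)cc(O)c1 | starting material
2 | 3,5-bis(triisopropylsilyloxy)phenol | Oc1cc(O[Si](C(C)C)(C(C)C)C(C)C)cc(O[Si](C(C)C)(C(C)C)C(C)C)c1 | intermediate
3 | 2-iodo-3,5-bis(triisopropylsilyloxy)phenol | Oc1cc(O[Si](C(C)C)(C(C)C)C(C)C)cc(O[Si](C(C)C)(C(C)C)C(C)C)c1I | intermediate
4 | (S)-but-3-ene-1,2-diol | C=C[C@@H](CO)O | starting material
5 | (S)-1-(tert-butyldimethylsilyloxy)but-3-en-2-ol | C=C[C@@H](CO[Si](C)(C)C(C)(C)C)O | intermediate
6 | 4-bromo-2,6-dimethoxyphenol | COc1cc(Br)cc(OC)c1O | starting material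
7 | (R)-5-bromo-2-{[1-(tert-butyldimethylsilyloxy)but-3-en-2-yl]oxy}-1,3-dimethoxybenzene | C=C[C@H](CO[Si](C)(C)C(C)(C)C)Oc1c(OC)cc(Br)cc1OC | intermediate
8 | (S)-2-(4-bromo-2,6-dimethoxyphenoxy)-3-(tert-butyldimethylsilyloxy)propanal | O=C[C@H](CO[Si](C)(C)C(C)(C)C)Oc1c(OC)cc(Br)cc1OC | intermediate
9 | 4-bromo-2-methoxyphenol | COc1cc(Br)ccc1O | starting material
10 | (4-bromo-2-methoxyphenoxy)triisopropylsilane | COc1cc(Br)ccc1O[Si](C(C)C)(C(C)C)C(C)C | intermediate
11 | [3-methoxy-4-(triisopropylsilyloxy)phenyl]lithium | COc1cc([Li])ccc1O[Si](C(C)C)(C(C)C)C(C)C | intermediate (not isolated)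
12 | [3-methoxy-4-(triisopropylsilyloxy)phenyl]titanium triisopropoxide | COc1cc([Ti](OC(C)C)(OC(C)C)OC(C)C)ccc1O[Si](C(C)C)(C(C)C)C(C)C | intermediate (not isolated)
13 | (1R,2S)-2-(4-bromo-2,6-dimethoxyphenoxy)-3-(tert-butyldimethylsilyloxy)-1-[3-methoxy-4-(triisopropylsilyloxy)phenyl]propan-1-ol | COc1cc([C@@H](O)[C@H](CO[Si](C)(C)C(C)(C)C)Oc2c(OC)cc(Br)cc2OC)ccc1O[Si](C(C)C)(C(C)C)C(C)C | intermediate
14 | (1R,2S)-2-(4-bromo-2,6-dimethoxyphenoxy)-1,3-bis(tert-butyldimethylsilyloxy)-1-[3-methoxy-4-(triisopropylsilyloxy)phenyl]propane | COc1cc([C@@H](O[Si](C)(C)C(C)(C)C)[C@H](CO[Si](C)(C)C(C)(C)C)Oc2c(OC)cc(Br)cc2OC)ccc1O[Si](C(C)C)(C(C)C)C(C)C | intermediate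
15 | ethynyltrimethylsilane | C#C[Si](C)(C)C | starting material
16 | (1R,2S)-1,3-bis(tert-butyldimethylsilyloxy)-2-[2,6-dimethoxy-4-(trimethylsilylethynyl)phenoxy]-1-[3-methoxy-4-(triisopropylsilyloxy)phenyl]propane | COc1cc([C@@H](O[Si](C)(C)C(C)(C)C)[C@H](CO[Si](C)(C)C(C)(C)C)Oc2c(OC)cc(C#C[Si](C)(C)C)cc2OC)ccc1O[Si](C(C)C)(C(C)C)C(C)C | intermediate
17 | (1R,2S)-1,3-bis(tert-butyldimethylsilyloxy)-2-(4-ethynyl-2,6-dimethoxyphenoxy)-1-[3-methoxy-4-(triisopropylsilyloxy)phenyl]propane | COc1cc([C@@H](O[Si](C)(C)C(C)(C)C)[C@H](CO[Si](C)(C)C(C)(C)C)Oc2c(OC)cc(C#C)cc2OC)ccc1O[Si](C(C)C)(C(C)C)C(C)C | intermediate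
18 | carbon monoxide | [C-]#[O+] | starting material
19 | 3-{4-[(1R,2S)-1,3-bis(tert-butyldimethylsilyloxy)-1-[3-methoxy-4-(triisopropylsilyloxy)phenyl]propan-2-yl]oxy-3,5-dimethoxyphenyl}-1-[2-hydroxy-4,6-bis(triisopropylsilyloxy)phenyl]prop-2-yn-1-one | COc1cc([C@@H](O[Si](C)(C)C(C)(C)C)[C@H](CO[Si](C)(C)C(C)(C)C)Oc2c(OC)cc(C#CC(=O)c3c(O)cc(O[Si](C(C)C)(C(C)C)C(C)C)cc3O[Si](C(C)C)(C(C)C)C(C)C)cc2OC)ccc1O[Si](C(C)C)(C(C)C)C(C)C | intermediate (not isolated)
20 | (E)-3-{4-[(1R,2S)-1,3-bis(tert-butyldimethylsilyloxy)-1-[3-methoxy-4-(triisopropylsilyloxy)phenyl]propan-2-yl]oxy-3,5-dimethoxyphenyl}-3-(diethylamino)-1-[2-hydroxy-4,6-bis(triisopropylsilyloxy)phenyl]prop-2-en-1-one (E expected; the geometry is lost on ring closure) | COc1cc([C@@H](O[Si](C)(C)C(C)(C)C)[C@H](CO[Si](C)(C)C(C)(C)C)Oc2c(OC)cc(/C(N(CC)CC)=C\C(=O)c3c(O)cc(O[Si](C(C)C)(C(C)C)C(C)C)cc3O[Si](C(C)C)(C(C)C)C(C)C)cc2OC)ccc1O[Si](C(C)C)(C(C)C)C(C)C | intermediate (not isolated)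
21 | 2-{4-[(1R,2S)-1,3-bis(tert-butyldimethylsilyloxy)-1-[3-methoxy-4-(triisopropylsilyloxy)phenyl]propan-2-yl]oxy-3,5-dimethoxyphenyl}-5,7-bis(triisopropylsilyloxy)-4H-chromen-4-one | COc1cc([C@@H](O[Si](C)(C)C(C)(C)C)[C@H](CO[Si](C)(C)C(C)(C)C)Oc2c(OC)cc(-c3cc(=O)c4c(O[Si](C(C)C)(C(C)C)C(C)C)cc(O[Si](C(C)C)(C(C)C)C(C)C)cc4o3)cc2OC)ccc1O[Si](C(C)C)(C(C)C)C(C)C | intermediate
22 | 5,7-dihydroxy-2-{4-[(1R,2S)-1,3-dihydroxy-1-(4-hydroxy-3-methoxyphenyl)propan-2-yl]oxy-3,5-dimethoxyphenyl}-4H-chromen-4-one | COc1cc([C@@H](O)[C@H](CO)Oc2c(OC)cc(-c3cc(=O)c4c(O)cc(O)cc4o3)cc2OC)ccc1O | intermediate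
23 | (2S,3R)-2-[4-(5,7-dihydroxy-4-oxo-4H-chromen-2-yl)-2,6-dimethoxyphenoxy]-3-hydroxy-3-(4-hydroxy-3-methoxyphenyl)propyl acetate (CNP0157817.1) | COc1cc([C@@H](O)[C@H](COC(C)=O)Oc2c(OC)cc(-c3cc(=O)c4c(O)cc(O)cc4o3)cc2OC)ccc1O | target

**Step count**

Total: 13 steps. Longest linear sequence: 10 steps (steps 3, 4, 5, 7, 8, 9, 10, 11, 12 and 13, starting from 4).

**Steps most likely to fail and fallbacks**

Step 11. Oxidative addition at the doubly ortho-substituted, electron-rich iodide may be sluggish, the aroylpalladium species may be captured by diethylamine, or alkynylation may occur without CO uptake. The fallback builds ring C without palladium and sets out from 17. Deprotonation (n-BuLi, THF, −78 °C) and addition of the lithium acetylide to 2,4,6-tris(triisopropylsilyloxy)benzaldehyde F1 (from commercial 2,4,6-trihydroxybenzaldehyde, TIPSOTf, 2,6-lutidine) would give the propargylic alcohol F2 as a mixture of carbinol epimers, which is of no consequence. MnO2 in CH2Cl2 would oxidise it to the ynone F3, and Et2NH in EtOH–THF would add to give the enaminone F4. TBAF/AcOH would then remove all six silyl groups, and the freed 2-hydroxyl would close ring C by addition and loss of diethylamine. The route is rejoined at 22, and 21 is bypassed.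

Step 7. The aryl transfer may show poor facial selectivity. The fallback sets C7'' by ketone reduction and sets out from 13, taken as the mixture of C7'' epimers delivered by the addition. Dess–Martin periodinane (NaHCO3, CH2Cl2) would oxidise the carbinol to the aryl ketone F5. Zn(BH4)2 in Et2O at −30 °C would then reduce it under chelation control, with zinc bridged between the carbonyl and ether oxygens and hydride delivered from the face of the C8'' hydrogen, the established way to anti 1,2-diol derivatives from α-alkoxy ketones. The route is rejoined at 13.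

Step 4. The Mitsunobu reaction may give low conversion with the doubly ortho-substituted phenol, SN2′ attack at the alkene terminus, or erosion of configuration. The fallback forms the aryl ether by SN2 displacement at a saturated carbon and sets out from 6. Commercial methyl (R)-2,3-dihydroxypropanoate would be silylated at the primary hydroxyl (TBSCl, imidazole) to methyl (R)-3-(tert-butyldimethylsilyloxy)-2-hydroxypropanoate F6 and converted (Tf2O, 2,6-lutidine, CH2Cl2, −78 °C) into the triflate F7. Displacement by 6 (K2CO3, MeCN, 0 °C → rt) with inversion would give methyl (S)-2-(4-bromo-2,6-dimethoxyphenoxy)-3-(tert-butyldimethylsilyloxy)propanoate F8. DIBAL-H (toluene, −78 °C) would then deliver the aldehyde, and the route is rejoined at 8; steps 3 and 5 are then not needed.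

Further compounds
F1 | step 11 | 2,4,6-tris(triisopropylsilyloxy)benzaldehyde | O=Cc1c(O[Si](C(C)C)(C(C)C)C(C)C)cc(O[Si](C(C)C)(C(C)C)C(C)C)cc1O[Si](C(C)C)(C(C)C)C(C)C
F2 | step 11 | 3-{4-[(1R,2S)-1,3-bis(tert-butyldimethylsilyloxy)-1-[3-methoxy-4-(triisopropylsilyloxy)phenyl]propan-2-yl]oxy-3,5-dimethoxyphenyl}-1-[2,4,6-tris(triisopropylsilyloxy)phenyl]prop-2-yn-1-ol (carbinol epimers) | COc1cc([C@@H](O[Si](C)(C)C(C)(C)C)[C@H](CO[Si](C)(C)C(C)(C)C)Oc2c(OC)cc(C#CC(O)c3c(O[Si](C(C)C)(C(C)C)C(C)C)cc(O[Si](C(C)C)(C(C)C)C(C)C)cc3O[Si](C(C)C)(C(C)C)C(C)C)cc2OC)ccc1O[Si](C(C)C)(C(C)C)C(C)C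
F3 | step 11 | 3-{4-[(1R,2S)-1,3-bis(tert-butyldimethylsilyloxy)-1-[3-methoxy-4-(triisopropylsilyloxy)phenyl]propan-2-yl]oxy-3,5-dimethoxyphenyl}-1-[2,4,6-tris(triisopropylsilyloxy)phenyl]prop-2-yn-1-one | COc1cc([C@@H](O[Si](C)(C)C(C)(C)C)[C@H](CO[Si](C)(C)C(C)(C)C)Oc2c(OC)cc(C#CC(=O)c3c(O[Si](C(C)C)(C(C)C)C(C)C)cc(O[Si](C(C)C)(C(C)C)C(C)C)cc3O[Si](C(C)C)(C(C)C)C(C)C)cc2OC)ccc1O[Si](C(C)C)(C(C)C)C(C)C
F4 | step 11 | (E)-3-{4-[(1R,2S)-1,3-bis(tert-butyldimethylsilyloxy)-1-[3-methoxy-4-(triisopropylsilyloxy)phenyl]propan-2-yl]oxy-3,5-dimethoxyphenyl}-3-(diethylamino)-1-[2,4,6-tris(triisopropylsilyloxy)phenyl]prop-2-en-1-one | COc1cc([C@@H](O[Si](C)(C)C(C)(C)C)[C@H](CO[Si](C)(C)C(C)(C)C)Oc2c(OC)cc(/C(N(CC)CC)=C\C(=O)c3c(O[Si](C(C)C)(C(C)C)C(C)C)cc(O[Si](C(C)C)(C(C)C)C(C)C)cc3O[Si](C(C)C)(C(C)C)C(C)C)cc2OC)ccc1O[Si](C(C)C)(C(C)C)C(C)C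
F5 | step 7 | (S)-2-(4-bromo-2,6-dimethoxyphenoxy)-3-(tert-butyldimethylsilyloxy)-1-[3-methoxy-4-(triisopropylsilyloxy)phenyl]propan-1-one | COc1cc(C(=O)[C@H](CO[Si](C)(C)C(C)(C)C)Oc2c(OC)cc(Br)cc2OC)ccc1O[Si](C(C)C)(C(C)C)C(C)C
F6 | step 4 | methyl (R)-3-(tert-butyldimethylsilyloxy)-2-hydroxypropanoate | COC(=O)[C@H](O)CO[Si](C)(C)C(C)(C)C
F7 | step 4 | methyl (R)-3-(tert-butyldimethylsilyloxy)-2-(trifluoromethylsulfonyloxy)propanoate | COC(=O)[C@H](OS(=O)(=O)C(F)(F)F)CO[Si](C)(C)C(C)(C)C
F8 | step 4 | methyl (S)-2-(4-bromo-2,6-dimethoxyphenoxy)-3-(tert-butyldimethylsilyloxy)propanoate | COC(=O)[C@@H](Oc1c(OC)cc(Br)cc1OC)CO[Si](C)(C)C(C)(C)C
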